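## Retrosynthetic overview

- Target 21 ← monosulfation of tetrahydroxyarene 20 ← reduction of dihydroxyquinone 19 ← oxidative unmasking of tetramethoxyarene 17. The arene travels as its tetramethyl ether until the end.
- Ring A ← C3–C4 bond by iron-hydride hydrogen-atom-transfer/Giese closure of a C5 isopropenyl group onto a C10 vinyl ketone (14 → 15), then removal of the C1 carbonyl.
- Ring B ← enantioselective intermolecular [4+2] forming C5–C6 and C9–C10 from aryl diene 6 and enal ester 7. The feature that calls for this is the ring-B cyclohexene: C7=C8 (methyl on C8) lies across the ring from the C5–C10 bond, and C9, C10 (quaternary) and C5 are three contiguous stereocentres.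
- Diene 6 ← arylcopper of 1,2,4,5-tetramethoxybenzene + (E)-5-bromo-3-methylpenta-1,3-diene.
- Ring order: arene (bought), ring B (step 3), ring A (step 8).

Key step: step 3

Assumption: the target is taken as the free aryl hydrogen sulfate as drawn; in practice it would be isolated as its pyridinium or sodium salt, which has the same organic structure.

Numbering used below: drimane numbering C1–C11 for the terpenoid part (C11 = benzylic CH2); arene C1' (bears C11), C2'/C6' (ortho), C3'/C5' (meta), C4' (CH). The target is (5S,9R,10S): H-5 and C11 on one face, the C10 methyl on the other.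

## Route

Step 1
Reactants: 1 3-methylpenta-1,4-dien-3-ol
Product: 2 (E)-5-bromo-3-methylpenta-1,3-diene (E-enriched mixture)
Conditions: 48% aq HBr, 0 °C; pentane extraction; used cold without distillation
Reagents that add atoms: hydrogen bromide, Br
Why: Acid ionises the tertiary bis-allylic alcohol to the 3-methylpentadienyl cation, which bromide captures at a primary terminus (allylic transposition, SN1'), and the E isomer should predominate under these equilibrating conditions.

Step 2
Reactants: 3 1,2,4,5-tetramethoxybenzene; 2 (E)-5-bromo-3-methylpenta-1,3-diene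
Product: 6 1,2,4,5-tetramethoxy-3-[(2E)-3-methylpenta-2,4-dien-1-yl]benzene, via aryllithium 4 (not isolated), via arylcopper 5 (not isolated)
Conditions: n-BuLi, THF, 0 °C → rt; CuBr·SMe2, −40 °C; then 2, −78 → 0 °C; chromatography on AgNO3-impregnated silica gel to remove the Z isomer
Reagents that add atoms: none
Why: Directed ortho-lithiation between two methoxy groups, transmetalation to copper and allylic substitution; attack at either primary terminus of the 3-methylpentadienyl unit gives the same constitution, and the tertiary central carbon is too hindered to compete.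

Step 3
Reactants: 6 1,2,4,5-tetramethoxy-3-[(2E)-3-methylpenta-2,4-dien-1-yl]benzene; 7 ethyl (E)-3-methyl-4-oxobut-2-enoate
Product: 8 ethyl (1R,5R,6R)-6-formyl-4,6-dimethyl-5-[(2,3,5,6-tetramethoxyphenyl)methyl]cyclohex-3-ene-1-carboxylate
Conditions: (S)-diphenylprolinol-derived B-o-tolyl oxazaborolidine (20 mol %), HNTf2 (18 mol %), CH2Cl2, −78 → −20 °C
Reagents that add atoms: none
Why: This is an oxazaborolidinium-catalysed Diels–Alder reaction of an α-substituted enal, a concerted but asynchronous [4+2] cycloaddition in which the boron-bound formyl group makes C5 (β to CHO) the most electrophilic carbon, so it bonds first to the unsubstituted diene terminus C6 while C10 joins the substituted terminus C9. Ring B closes by intermolecular suprafacial [4+2] cycloaddition, both new bonds (C5–C6, C9–C10) forming on one face of the s-cis diene, whose central bond becomes the C7=C8 alkene. C5 and C10 carry the ester and formyl arms trans because the E geometry of 7 is transferred stereospecifically, and C9 is set by the formyl-endo transition state on the E diene, which places the arylmethyl group cis to CHO and anti to the C10 methyl. Absolute configuration comes from the catalyst: the s-trans enal sits on boron with its formyl C–H against the ring oxygen and its C=C stacked over a phenyl group, which should leave the Re face at C10 open, the same facial sense known for 2-methylacrolein with this catalyst class. The step needs ortho-type regiochemistry, formyl-endo topology and one enantioface; the first two rest on the aldehyde being a stronger Lewis base than the ester and on the terminal substituent of the diene outweighing its internal methyl group, and any residual Z diene cannot reach the s-cis conformation and stays behind.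

Step 4
Reactants: 8 ethyl (1R,5R,6R)-6-formyl-4,6-dimethyl-5-[(2,3,5,6-tetramethoxyphenyl)methyl]cyclohex-3-ene-1-carboxylate
Product: 10 trans-fused γ-lactone 3-ethenyl-3a,5-dimethyl-4-[(2,3,5,6-tetramethoxyphenyl)methyl]-3a,4,7,7a-tetrahydro-2-benzofuran-1(3H)-one (both C1 epimers), via hydroxy ester 9 (not isolated)
Conditions: CH2=CHMgBr (1.1 equiv), THF, −78 °C → rt; aq NH4Cl
Reagents that add atoms: vinylmagnesium bromide, C=C[Mg]Br
Why: Chemoselective Grignard 1,2-addition to the aldehyde in the presence of the ester at low temperature, after which the alkoxide lactonises onto the neighbouring ester on warming; the new C1 carbinol centre forms as a mixture that is erased in step 6.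

Step 5
Reactants: 10 trans-fused γ-lactone (both C1 epimers)
Product: 12 2-[6-(1-hydroxyprop-2-en-1-yl)-4,6-dimethyl-5-[(2,3,5,6-tetramethoxyphenyl)methyl]cyclohex-3-en-1-yl]propan-2-ol (ring configuration as in 8), via hydroxy methyl ketone 11 (not isolated)
Conditions: MeLi (4 equiv), THF, −78 → 0 °C; H2O
Reagents that add atoms: methyllithium, [Li]C
Why: Double addition of methyllithium to the lactone carbonyl through the methyl ketone gives the tertiary carbinol that carries both future C4 methyl groups, and addition at low temperature should outpace enolisation at C5.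

Step 6
Reactants: 12 diol
Product: 13 1-[6-(2-hydroxypropan-2-yl)-1,3-dimethyl-2-[(2,3,5,6-tetramethoxyphenyl)methyl]cyclohex-3-en-1-yl]prop-2-en-1-one
Conditions: Dess–Martin periodinane, CH2Cl2, 0 °C → rt
Reagents that add atoms: none
Why: Dess–Martin oxidation converts the secondary allylic alcohol into the vinyl ketone while the tertiary alcohol cannot be oxidised, and the C1 epimer mixture converges to one compound.

Step 7
Reactants: 13 hydroxy vinyl ketone
Product: 14 1-[1,3-dimethyl-6-(prop-1-en-2-yl)-2-[(2,3,5,6-tetramethoxyphenyl)methyl]cyclohex-3-en-1-yl]prop-2-en-1-one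
Conditions: Burgess reagent, toluene, BHT (cat.), 50 °C
Reagents that add atoms: none
Why: Burgess dehydration (syn elimination through the sulfamate ester) of the tertiary alcohol should favour loss of a methyl hydrogen, because the alternative tetrasubstituted C4=C5 alkene would be strained against the quaternary C10, and the neutral conditions spare the vinyl ketone.

Step 8
Reactants: 14 isopropenyl vinyl ketone
Product: 15 (5S,9R,10S)-decalin C1 ketone 4,4,7,8a-tetramethyl-8-[(2,3,5,6-tetramethoxyphenyl)methyl]-3,4,4a,5,8,8a-hexahydronaphthalen-1(2H)-one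
Conditions: Fe(acac)3 (30 mol %), PhSiH3, EtOH/ethylene glycol, 60 °C
Reagents that add atoms: none
Why: Iron-hydride hydrogen-atom transfer to the 1,1-disubstituted alkene (reductive olefin coupling) gives the tertiary C4 radical, which adds to the terminal carbon C3 of the vinyl ketone in a 6-endo-trig Giese closure of ring A; no new stereocentre forms and the trans ring fusion is already fixed at C5 and C10.

Step 9
Reactants: 15 decalin C1 ketone
Product: 17 1,2,4,5-tetramethoxy-3-{[(1R,4aS,8aS)-2,5,5,8a-tetramethyl-1,4,4a,5,6,7,8,8a-octahydronaphthalen-1-yl]methyl}benzene, via hydrazone 16 (not isolated)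
Conditions: N2H4·H2O, KOH, diethylene glycol, 130 → 200 °C
Reagents that add atoms: none
Why: Wolff–Kishner reduction (Huang-Minlon procedure) removes the C1 carbonyl; C10 is quaternary so nothing can epimerise, and the isolated alkene and the aryl methyl ethers should tolerate hot hydroxide.

Step 10
Reactants: 17 tetramethoxyarene
Product: 18 2,5-dimethoxy-3-{[(1R,4aS,8aS)-2,5,5,8a-tetramethyl-1,4,4a,5,6,7,8,8a-octahydronaphthalen-1-yl]methyl}cyclohexa-2,5-diene-1,4-dione
Conditions: (NH4)2Ce(NO3)6, MeCN/H2O, 0 °C
Reagents that add atoms: water, O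
Why: Oxidative demethylation of a para-dimethoxy pair through the arene radical cation gives the 2,5-dimethoxy-1,4-benzoquinone; the two para pairs are equivalent by symmetry, so one quinone should result, and isolated trisubstituted alkenes survive this oxidant.

Step 11
Reactants: 18 dimethoxyquinone
Product: 19 2,5-dihydroxy-3-{[(1R,4aS,8aS)-2,5,5,8a-tetramethyl-1,4,4a,5,6,7,8,8a-octahydronaphthalen-1-yl]methyl}cyclohexa-2,5-diene-1,4-dione
Conditions: 2 M aq NaOH, EtOH, 60 °C; then dilute HCl, 0 °C
Reagents that add atoms: sodium hydroxide, [Na+].[OH-]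
Why: Both methoxy groups are vinylogous esters and undergo addition–elimination with hydroxide (vinylogous saponification), the classical entry to 3-alkyl-2,5-dihydroxybenzoquinones.

Step 12
Reactants: 19 dihydroxyquinone
Product: 20 3-{[(1R,4aS,8aS)-2,5,5,8a-tetramethyl-1,4,4a,5,6,7,8,8a-octahydronaphthalen-1-yl]methyl}benzene-1,2,4,5-tetrol
Conditions: Na2S2O4, EtOAc/H2O, rt, argon; dried extract used at once
Reagents that add atoms: none
Why: Dithionite reduction of the quinone gives the tetrahydroxyarene, which is kept under argon because it re-oxidises easily.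

Step 13
Reactants: 20 tetrahydroxyarene
Product: 21 2,4,5-trihydroxy-3-{[(1R,4aS,8aS)-2,5,5,8a-tetramethyl-1,4,4a,5,6,7,8,8a-octahydronaphthalen-1-yl]methyl}phenyl hydrogen sulfate (target)
Conditions: SO3·pyridine (1.0 equiv), pyridine/DMF, 0 °C, argon; degassed reverse-phase chromatography
Reagents that add atoms: sulfur trioxide pyridine complex, [O-]S(=O)(=O)[n+]1ccccc1
Why: O-Sulfonation of a phenol by SO3·pyridine; the C2' and C6' hydroxyls are flanked by the bulky decalinylmethyl group, whereas the C3' and C5' hydroxyls sit next to the aromatic C–H and are equivalent by symmetry, so one equivalent of reagent should sulfate one of the latter.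

## Compound list

1 | 3-methylpenta-1,4-dien-3-ol | C=CC(C)(O)C=C | starting material
2 | (E)-5-bromo-3-methylpenta-1,3-diene | C=C/C(C)=C/CBr | intermediate
3 | 1,2,4,5-tetramethoxybenzene | COc1cc(OC)c(OC)cc1OC | starting material
4 | (2,3,5,6-tetramethoxyphenyl)lithium (not isolated) | [Li]c1c(OC)c(OC)cc(OC)c1OC | intermediate
5 | (2,3,5,6-tetramethoxyphenyl)copper (not isolated) | [Cu]c1c(OC)c(OC)cc(OC)c1OC | intermediate
6 | 1,2,4,5-tetramethoxy-3-[(2E)-3-methylpenta-2,4-dien-1-yl]benzene | C=C/C(C)=C/Cc1c(OC)c(OC)cc(OC)c1OC | intermediate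
7 | ethyl (E)-3-methyl-4-oxobut-2-enoate | CCOC(=O)/C=C(\C)C=O | starting material
8 | ethyl (1R,5R,6R)-6-formyl-4,6-dimethyl-5-[(2,3,5,6-tetramethoxyphenyl)methyl]cyclohex-3-ene-1-carboxylate | CC1=CC[C@@H](C(=O)OCC)[C@](C)(C=O)[C@@H]1Cc1c(OC)c(OC)cc(OC)c1OC | intermediate
9 | hydroxy ester: 8 with CHO replaced by CH(OH)CH=CH2, C1 epimers (not isolated) | CC1=CC[C@@H](C(=O)OCC)[C@](C)(C(O)C=C)[C@@H]1Cc1c(OC)c(OC)cc(OC)c1OC | intermediate
10 | trans-fused γ-lactone, 3-ethenyl-3a,5-dimethyl-4-[(2,3,5,6-tetramethoxyphenyl)methyl]-3a,4,7,7a-tetrahydro-2-benzofuran-1(3H)-one, C1 epimers | CC1=CC[C@H]2C(=O)OC(C=C)[C@]2(C)[C@@H]1Cc1c(OC)c(OC)cc(OC)c1OC | intermediate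
11 | hydroxy methyl ketone: C5 acetyl, C10 CH(OH)CH=CH2 (not isolated) | CC1=CC[C@@H](C(C)=O)[C@](C)(C(O)C=C)[C@@H]1Cc1c(OC)c(OC)cc(OC)c1OC | intermediate
12 | diol: C5 2-hydroxypropan-2-yl, C10 CH(OH)CH=CH2, C1 epimers | CC1=CC[C@@H](C(C)(C)O)[C@](C)(C(O)C=C)[C@@H]1Cc1c(OC)c(OC)cc(OC)c1OC | intermediate
13 | hydroxy vinyl ketone: C5 2-hydroxypropan-2-yl, C10 acryloyl | CC1=CC[C@@H](C(C)(C)O)[C@](C)(C(=O)C=C)[C@@H]1Cc1c(OC)c(OC)cc(OC)c1OC | intermediate
14 | isopropenyl vinyl ketone: C5 prop-1-en-2-yl, C10 acryloyl | CC1=CC[C@@H](C(C)=C)[C@](C)(C(=O)C=C)[C@@H]1Cc1c(OC)c(OC)cc(OC)c1OC | intermediate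
15 | (5S,9R,10S)-decalin C1 ketone, trans-fused | CC1=CC[C@H]2C(C)(C)CCC(=O)[C@]2(C)[C@@H]1Cc1c(OC)c(OC)cc(OC)c1OC | intermediate
16 | C1 hydrazone of 15 (not isolated) | CC1=CC[C@H]2C(C)(C)CCC(=NN)[C@]2(C)[C@@H]1Cc1c(OC)c(OC)cc(OC)c1OC | intermediate
17 | 1,2,4,5-tetramethoxy-3-{[(1R,4aS,8aS)-2,5,5,8a-tetramethyl-1,4,4a,5,6,7,8,8a-octahydronaphthalen-1-yl]methyl}benzene | CC1=CC[C@H]2C(C)(C)CCC[C@]2(C)[C@@H]1Cc1c(OC)c(OC)cc(OC)c1OC | intermediate
18 | 3-(decalinylmethyl)-2,5-dimethoxy-1,4-benzoquinone | CC1=CC[C@H]2C(C)(C)CCC[C@]2(C)[C@@H]1CC1=C(OC)C(=O)C=C(OC)C1=O | intermediate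
19 | 3-(decalinylmethyl)-2,5-dihydroxy-1,4-benzoquinone | CC1=CC[C@H]2C(C)(C)CCC[C@]2(C)[C@@H]1CC1=C(O)C(=O)C=C(O)C1=O | intermediate
20 | 3-(decalinylmethyl)benzene-1,2,4,5-tetrol | CC1=CC[C@H]2C(C)(C)CCC[C@]2(C)[C@@H]1Cc1c(O)c(O)cc(O)c1O | intermediate
21 | 2,4,5-trihydroxy-3-{[(1R,4aS,8aS)-2,5,5,8a-tetramethyl-1,4,4a,5,6,7,8,8a-octahydronaphthalen-1-yl]methyl}phenyl hydrogen sulfate | CC1=CC[C@H]2C(C)(C)CCC[C@]2(C)[C@@H]1Cc1c(O)c(O)cc(OS(=O)(=O)O)c1O | target

## Step count and risks

Total steps: 13. Longest linear sequence: 13 steps (1 → 21); 3 enters at step 2 and 7 at step 3.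

Steps most likely to fail:

1. Step 3. The trisubstituted diene may turn over slowly, and enantioface control or formyl-endo topology may erode because the ester competes for the endo position. If only the sense of induction is wrong, the (R)-catalyst is used instead. The fallback sets out from 6 and 7: the cycloaddition is promoted by an achiral Lewis acid (Me2AlCl, CH2Cl2, −78 °C), which should give the same regio- and endo-isomer as a racemate, that is 8 together with its mirror image, ethyl (1S,5S,6S)-6-formyl-4,6-dimethyl-5-[(2,3,5,6-tetramethoxyphenyl)methyl]cyclohex-3-ene-1-carboxylate F1. The enantiomers are separated by preparative supercritical-fluid chromatography on a chiral stationary phase, and the route is rejoined at 8.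

2. Step 8. Hydrogen-atom transfer may go to the C7=C8 alkene (then closing from C8 onto C3), or the vinyl ketone may simply be reduced without cyclisation. The fallback sets out from 13 and generates the C4 radical site-specifically. The tertiary alcohol is acylated with N-phthalimidoyl chlorooxalate (Et3N, DMAP, THF) to give the tert-alkyl N-phthalimidoyl oxalate of 13 F2. Visible-light photoredox fragmentation (Ru(bpy)3(PF6)2, Hantzsch ester, i-Pr2NEt·HBF4, blue light) releases the tertiary radical, which closes 6-endo onto the vinyl ketone. The route is rejoined at 15, and step 7 is no longer needed.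

3. Step 13. Sulfation may run on to the bis-sulfate, some reaction may occur at the hindered C2'/C6' hydroxyls, and the polyphenol may re-oxidise in air during isolation of the charged product. The fallback sets out from 20 and uses a protected sulfate: 2,2,2-trichloroethyl chlorosulfate (1 equiv, Et3N, DMAP, THF, −20 °C) gives the neutral 2,4,5-trihydroxy-3-(decalinylmethyl)phenyl 2,2,2-trichloroethyl sulfate F3. This diester can be separated from regioisomers and bis-sulfated material on silica. Reductive removal of the trichloroethyl group (Zn, HCO2NH4, MeOH) then gives 21.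

Further compounds
F1 | step 3 | ethyl (1S,5S,6S)-6-formyl-4,6-dimethyl-5-[(2,3,5,6-tetramethoxyphenyl)methyl]cyclohex-3-ene-1-carboxylate (enantiomer of 8) | CC1=CC[C@H](C(=O)OCC)[C@@](C)(C=O)[C@H]1Cc1c(OC)c(OC)cc(OC)c1OC
F2 | step 8 | tert-alkyl N-phthalimidoyl oxalate of 13 | CC1=CC[C@@H](C(C)(C)OC(=O)C(=O)ON2C(=O)c3ccccc3C2=O)[C@](C)(C(=O)C=C)[C@@H]1Cc1c(OC)c(OC)cc(OC)c1OC
F3 | step 13 | 2,4,5-trihydroxy-3-(decalinylmethyl)phenyl 2,2,2-trichloroethyl sulfate | CC1=CC[C@H]2C(C)(C)CCC[C@]2(C)[C@@H]1Cc1c(O)c(O)cc(OS(=O)(=O)OCC(Cl)(Cl)Cl)c1O
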